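**Retrosynthetic overview**

1. Locants: drimane C1–C12 (C11 = CH2 on C9, C12 = exocyclic CH2 on C8); carbocycle C1' (C=O), C2'=C3' (C3' carries CH2O–HMG), C4' (CHOH), C5'/C6' (oxirane, C6' carries C11).
2. Endgame: HMG half-ester (from (R)-mevalonolactone) ⇒ diol; C3'–CH2OH ⇒ C3'–I (Stille); cis-oxirane ⇒ OH-directed epoxidation of C5'=C6'; C4'–OH ⇒ CBS reduction of a C4' ketone.
3. Key disconnection C11–C6': with C1' masked as its dimethyl ketal and C4' at the ketone level, the ring is the mirror-symmetric cross-conjugated dienone 4,4-dimethoxycyclohexa-2,5-dienone, in which C6' is a β-carbon of the C4' enone. Copper-catalysed conjugate addition of the drimanylmethyl Grignard reagent and re-oxidation of the enolate amount to a C–H alkylation that delivers the whole C23 skeleton with C4' (free ketone) and C1' (ketal) already differentiated.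
4. Drimane half: (+)-sclareolide ⇒ lactol ⇒ alkoxy-radical fragmentation to the C11 iodide ⇒ dehydration to the 8(12)-ene.
5. Ring order: decalin (rings A/B) from the chiral pool, carbocycle bought intact, oxirane formed last (step 8).

Key step: step 5

Remark: (+)-sclareolide, 4,4-dimethoxycyclohexa-2,5-dien-1-one and (R)-(−)-mevalonolactone are taken as commercial; "drim-8(12)-en-11-yl" stands for [(1S,4aS,8aS)-5,5,8a-trimethyl-2-methylidenedecahydronaphthalen-1-yl]methyl; the CIP descriptors at C4' and at the HMG carbon change along the route only because substituent priorities change, not the spatial arrangement.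

**Step 1**
Reactants: 1 (+)-sclareolide
Product: 2 sclareolide lactol (hemiacetal of 1, both anomers)
Conditions: DIBAL-H, CH2Cl2, −78 °C
Reagents that add atoms: none
Why: Partial reduction of a γ-lactone to the lactol by DIBAL-H at low temperature; no decalin stereocentre is touched and the anomeric centre is destroyed in step 2.

**Step 2**
Reactants: 2 sclareolide lactol
Product: 3 11-iododriman-8α-yl formate
Conditions: PhI(OAc)2, I2, cyclohexane, hν (visible), 25 °C
Reagents that add atoms: iodine, II
Why: Suárez hypoiodite fragmentation: the lactol alkoxy radical undergoes β-scission of the bond between the lactol carbon and C11, iodine traps the C11 radical and the lactol carbon stays as the formate on the 8α-oxygen, so C5, C8, C9 and C10 keep their configuration.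

**Step 3**
Reactants: 3 11-iododriman-8α-yl formate
Product: 4 11-iododriman-8α-ol
Conditions: KHCO3, MeOH, 25 °C
Reagents that add atoms: none
Why: Mild base-catalysed transesterification of a formate; bicarbonate keeps the tertiary alkoxide concentration too low for Grob fragmentation or oxetane closure onto the γ-iodide.

**Step 4**
Reactants: 4 11-iododriman-8α-ol
Product: 5 11-iododrim-8(12)-ene (albicanyl iodide)
Conditions: SOCl2, pyridine, CH2Cl2, −78 °C
Reagents that add atoms: none
Why: E2 dehydration through the chlorosulfite: the equatorial 8α leaving group has antiperiplanar hydrogens only on the axial C12 methyl, so the exocyclic 8(12)-alkene should predominate, and minor endocyclic isomers are to be removed on AgNO3-impregnated silica.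

**Step 5**
Reactants: 5 11-iododrim-8(12)-ene; 6 4,4-dimethoxycyclohexa-2,5-dien-1-one
Product: 9 3-(drim-8(12)-en-11-yl)-4,4-dimethoxycyclohexa-2,5-dien-1-one, via drimenylmagnesium iodide 7 (not isolated), via silyl dienol ether 8 (not isolated)
Conditions: (i) Mg, Et2O, 35 °C; (ii) 6, CuBr·SMe2 (10 mol%), TMSCl, DMPU, THF, −78 °C; (iii) crude 8, Pd(OAc)2, MeCN, 25 °C
Reagents that add atoms: none
Why: Magnesium insertion gives the primary Grignard reagent 7, which under copper catalysis transfers the drimanylmethyl group to a β-carbon of dienone 6 (π-complex, Cu(III) intermediate, reductive elimination) while TMSCl traps the enolate as silyl dienol ether 8; Pd(OAc)2 then forms the α-palladio ketone and eliminates the only β-hydrogen (C6'–H), so the C5'=C6' alkene returns and the net result is C–H alkylation at C6'. The closest known reaction types are the TMSCl-accelerated copper-catalysed conjugate addition of Grignard reagents to enones, long used on p-quinone monoketals, and the Saegusa–Ito dehydrogenation. No ring is closed. The only new stereocentre, C6' of 8, is transient and both epimers converge on 9, so no facial control is needed. The step needs 1,4- over 1,2-addition, which copper and TMSCl secure; mono-addition, which follows because 8 is no longer a Michael acceptor; and site selectivity, which the mirror plane of 6 through C1' and C4' makes moot. Dehydrogenation can only run towards C6' because the other side (C2'=C3') is already unsaturated.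

**Step 6**
Reactants: 9 3-(drim-8(12)-en-11-yl)-4,4-dimethoxycyclohexa-2,5-dien-1-one
Product: 10 5-(drim-8(12)-en-11-yl)-2-iodo-4,4-dimethoxycyclohexa-2,5-dien-1-one
Conditions: I2, pyridine, CH2Cl2, 0 → 25 °C
Reagents that add atoms: iodine, II
Why: Pyridine–iodine α-iodination of an enone (pyridine adds to the β-carbon, the enolate is iodinated, pyridine is expelled); only C2' can accept pyridine because the other β-carbon (C6') is fully substituted, so iodine should enter at C3' alone.

**Step 7**
Reactants: 10 5-(drim-8(12)-en-11-yl)-2-iodo-4,4-dimethoxycyclohexa-2,5-dien-1-one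
Product: 11 (1S)-5-(drim-8(12)-en-11-yl)-2-iodo-4,4-dimethoxycyclohexa-2,5-dien-1-ol
Conditions: (R)-Me-CBS (20 mol%), catecholborane, toluene, −78 °C; MeOH then aq. NaOH work-up
Reagents that add atoms: none
Why: Corey–Bakshi–Shibata reduction in which the α-iodovinyl arm is the large group and the unsubstituted vinyl arm the small one, so the (R)-catalyst should deliver hydride to the face that gives the C4' configuration of the target; catecholborane at −78 °C does not hydroborate the exocyclic alkene and the basic work-up protects the acid-labile dienol ketal.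

**Step 8**
Reactants: 11 (1S)-5-(drim-8(12)-en-11-yl)-2-iodo-4,4-dimethoxycyclohexa-2,5-dien-1-ol
Product: 12 (1R,2S,6R)-6-(drim-8(12)-en-11-yl)-3-iodo-5,5-dimethoxy-7-oxabicyclo[4.1.0]hept-3-en-2-ol (oxirane cis to OH)
Conditions: VO(acac)2 (5 mol%), t-BuOOH (decane), CH2Cl2, 0 °C
Reagents that add atoms: tert-butyl hydroperoxide, CC(C)(C)OO
Why: Vanadium-catalysed hydroxyl-directed epoxidation delivers oxygen syn to the C4' hydroxyl and so sets C5' and C6' cis to it; the electron-poor iodoalkene is far less nucleophilic than the alkyl-substituted C5'=C6' alkene, and the exocyclic alkene has no directing hydroxyl.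

**Step 9**
Reactants: 12 iodo epoxy alcohol
Product: 13 (1R,2R,6R)-6-(drim-8(12)-en-11-yl)-3-(hydroxymethyl)-5,5-dimethoxy-7-oxabicyclo[4.1.0]hept-3-en-2-ol
Conditions: Bu3SnCH2OH, Pd(PPh3)4 (10 mol%), 1,4-dioxane, 85 °C
Reagents that add atoms: (tributylstannyl)methanol, OC[Sn](CCCC)(CCCC)CCCC
Why: Stille coupling of an alkenyl iodide with a hydroxymethyl stannane proceeds with retention at the sp2 carbon and touches no stereocentre; it is placed before the allyl ester enters the molecule.

**Step 10**
Reactants: 14 (R)-(−)-mevalonolactone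
Product: 16 allyl (3R)-3,5-dihydroxy-3-methylpentanoate, via potassium (R)-mevalonate 15 (not isolated)
Conditions: KOH, MeOH/H2O, 25 °C, evaporate; allyl bromide, DMF, 25 °C
Reagents that add atoms: potassium hydroxide, [K+].[OH-]; allyl bromide, C=CCBr
Why: Saponification of the δ-lactone and SN2 O-alkylation of the carboxylate; the quaternary stereocentre is not involved.

**Step 11**
Reactants: 16 allyl (3R)-3,5-dihydroxy-3-methylpentanoate
Product: 17 (3R)-5-(allyloxy)-3-hydroxy-3-methyl-5-oxopentanoic acid
Conditions: TEMPO (20 mol%), PhI(OAc)2, MeCN/H2O (1:1), 0 → 25 °C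
Reagents that add atoms: water, O
Why: TEMPO/PhI(OAc)2 oxidation of the primary alcohol to the acid leaves the tertiary alcohol and the allyl ester alone; the former C5 arm of mevalonate becomes the arm that will be esterified, which fixes the HMG configuration of the target.

**Step 12**
Reactants: 13 diol; 17 (3R)-5-(allyloxy)-3-hydroxy-3-methyl-5-oxopentanoic acid
Product: 18 allyl ester of the C1' dimethyl ketal of the target (HMG carbon S)
Conditions: DCC, DMAP (10 mol%), CH2Cl2, −20 → 0 °C
Reagents that add atoms: none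
Why: Steglich esterification should acylate the primary allylic hydroxyl in preference to the hindered secondary C4' hydroxyl next to the oxirane, and the tertiary hydroxyl of 17 does not compete.

**Step 13**
Reactants: 18 allyl ester ketal
Product: 19 C1' dimethyl ketal of the target (free acid)
Conditions: Pd(PPh3)4 (5 mol%), morpholine, THF, 0 °C
Reagents that add atoms: none
Why: Tsuji–Trost deallylation; the unsubstituted allyl ester ionises much faster than the trisubstituted allylic ester that links the side chain to the ring, and no enone is present yet.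

**Step 14**
Reactants: 19 ketal acid
Product: 20 target, (3S)-5-{[(1R,2R,6R)-6-(drim-8(12)-en-11-yl)-2-hydroxy-5-oxo-7-oxabicyclo[4.1.0]hept-3-en-3-yl]methoxy}-3-hydroxy-3-methyl-5-oxopentanoic acid
Conditions: PPTS, acetone/H2O (9:1), 35 °C
Reagents that add atoms: water, O
Why: Acid-catalysed hydrolysis of the allylic dimethyl ketal unveils the C1' enone; the α-keto oxirane, the cis hydroxyl, the exocyclic alkene and the β-hydroxy ester should tolerate these mild conditions.

**Compound list**

1 | (+)-sclareolide, (3aR,5aS,9aS,9bR)-3a,6,6,9a-tetramethyldecahydronaphtho[2,1-b]furan-2(1H)-one | CC1(C)CCC[C@@]2(C)[C@H]1CC[C@@]1(C)OC(=O)C[C@H]21 | starting material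
2 | sclareolide lactol (2-hydroxy analogue of 1, both anomers) | CC1(C)CCC[C@@]2(C)[C@H]1CC[C@@]1(C)OC(O)C[C@H]21 | intermediate
3 | 11-iododriman-8α-yl formate | CC1(C)CCC[C@@]2(C)[C@H]1CC[C@@](C)(OC=O)[C@@H]2CI | intermediate
4 | 11-iododriman-8α-ol | CC1(C)CCC[C@@]2(C)[C@H]1CC[C@@](C)(O)[C@@H]2CI | intermediate
5 | 11-iododrim-8(12)-ene (albicanyl iodide) | C=C1CC[C@H]2C(C)(C)CCC[C@]2(C)[C@H]1CI | intermediate
6 | 4,4-dimethoxycyclohexa-2,5-dien-1-one | O=C1C=CC(OC)(OC)C=C1 | starting material
7 | (drim-8(12)-en-11-yl)magnesium iodide | I[Mg]C[C@H]1C(=C)CC[C@H]2C(C)(C)CCC[C@]12C | intermediate (not isolated)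
8 | {[3-(drim-8(12)-en-11-yl)-4,4-dimethoxycyclohexa-1,5-dien-1-yl]oxy}trimethylsilane (both C3 epimers) | C[Si](C)(C)OC1=CC(C[C@H]2C(=C)CC[C@H]3C(C)(C)CCC[C@]23C)C(OC)(OC)C=C1 | intermediate (not isolated)
9 | 3-(drim-8(12)-en-11-yl)-4,4-dimethoxycyclohexa-2,5-dien-1-one | O=C1C=CC(OC)(OC)C(C[C@H]2C(=C)CC[C@H]3C(C)(C)CCC[C@]23C)=C1 | intermediate
10 | 5-(drim-8(12)-en-11-yl)-2-iodo-4,4-dimethoxycyclohexa-2,5-dien-1-one | O=C1C(I)=CC(OC)(OC)C(C[C@H]2C(=C)CC[C@H]3C(C)(C)CCC[C@]23C)=C1 | intermediate
11 | (1S)-5-(drim-8(12)-en-11-yl)-2-iodo-4,4-dimethoxycyclohexa-2,5-dien-1-ol | O[C@@H]1C(I)=CC(OC)(OC)C(C[C@H]2C(=C)CC[C@H]3C(C)(C)CCC[C@]23C)=C1 | intermediate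
12 | (1R,2S,6R)-6-(drim-8(12)-en-11-yl)-3-iodo-5,5-dimethoxy-7-oxabicyclo[4.1.0]hept-3-en-2-ol | C=C1CC[C@H]2C(C)(C)CCC[C@]2(C)[C@H]1C[C@@]12O[C@@H]1[C@H](O)C(I)=CC2(OC)OC | intermediate
13 | (1R,2R,6R)-6-(drim-8(12)-en-11-yl)-3-(hydroxymethyl)-5,5-dimethoxy-7-oxabicyclo[4.1.0]hept-3-en-2-ol | C=C1CC[C@H]2C(C)(C)CCC[C@]2(C)[C@H]1C[C@@]12O[C@@H]1[C@H](O)C(CO)=CC2(OC)OC | intermediate
14 | (R)-(−)-mevalonolactone | C[C@]1(O)CC(=O)OCC1 | starting material
15 | potassium (R)-mevalonate | C[C@@](O)(CCO)CC(=O)[O-].[K+] | intermediate (not isolated)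
16 | allyl (3R)-3,5-dihydroxy-3-methylpentanoate | C[C@@](O)(CCO)CC(=O)OCC=C | intermediate
17 | (3R)-5-(allyloxy)-3-hydroxy-3-methyl-5-oxopentanoic acid | C[C@@](O)(CC(=O)O)CC(=O)OCC=C | intermediate
18 | 1-allyl 5-{[(1R,2R,6R)-6-(drim-8(12)-en-11-yl)-2-hydroxy-5,5-dimethoxy-7-oxabicyclo[4.1.0]hept-3-en-3-yl]methyl} (3S)-3-hydroxy-3-methylpentanedioate | C=C1CC[C@H]2C(C)(C)CCC[C@]2(C)[C@H]1C[C@@]12O[C@@H]1[C@H](O)C(COC(=O)C[C@@](C)(O)CC(=O)OCC=C)=CC2(OC)OC | intermediate
19 | (3S)-5-{[(1R,2R,6R)-6-(drim-8(12)-en-11-yl)-2-hydroxy-5,5-dimethoxy-7-oxabicyclo[4.1.0]hept-3-en-3-yl]methoxy}-3-hydroxy-3-methyl-5-oxopentanoic acid | C=C1CC[C@H]2C(C)(C)CCC[C@]2(C)[C@H]1C[C@@]12O[C@@H]1[C@H](O)C(COC(=O)C[C@@](C)(O)CC(=O)O)=CC2(OC)OC | intermediate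
20 | CNP0158101.1, (3S)-5-{[(1R,2R,6R)-6-(drim-8(12)-en-11-yl)-2-hydroxy-5-oxo-7-oxabicyclo[4.1.0]hept-3-en-3-yl]methoxy}-3-hydroxy-3-methyl-5-oxopentanoic acid | C=C1CC[C@H]2C(C)(C)CCC[C@]2(C)[C@H]1C[C@@]12O[C@@H]1[C@H](O)C(COC(=O)C[C@@](C)(O)CC(=O)O)=CC2=O | target

**Totals**

Total step count: 14. Longest linear sequence: 12 steps (steps 1–9 and 12–14, from (+)-sclareolide).

**Steps most likely to fail**

Step 5. The β-branched Grignard reagent may form sluggishly, with Wurtz coupling or reduction. Copper-to-carbon transfer to a β-carbon flanked by the ketal quaternary centre may be slow enough for 1,2-addition to compete. The dehydrogenation may stall if the silyl dienol ether hydrolyses first. The fallback moves the bond formation to the arene stage and sets out from 5. Zinc insertion (Zn, LiCl, THF) gives (drim-8(12)-en-11-yl)zinc iodide F2. Commercial 3-bromo-4-methoxyphenol is silylated (TBSCl, imidazole) to tert-butyl(3-bromo-4-methoxyphenoxy)dimethylsilane F1. Negishi coupling of F2 with F1 (Pd(OAc)2, CPhos, THF, 25–50 °C) should give the aryl silyl ether F3, and TBAF frees 3-(drim-8(12)-en-11-yl)-4-methoxyphenol F4. Oxidative dearomatisation of F4 with PhI(OAc)2 in MeOH at 0 °C gives the p-quinone monoketal, which is 9, where the route is rejoined.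

Step 9. Transmetalation of the sp3 hydroxymethyl stannane is slow, and at the temperature needed protodeiodination or thermal degradation of the epoxy alcohol may overtake coupling. The fallback changes the one-carbon source and sets out from 12. Palladium-catalysed methoxycarbonylation (CO 1 atm, Pd(OAc)2, dppf, Et3N, MeOH/DMF, 50 °C) should give the C3' methyl ester F5. DIBAL-H (CH2Cl2, −78 °C) then reduces the unsaturated ester to the allylic alcohol, and the route is rejoined at 13.

Step 7. The bis-allylic dienol ketal can lose methanol and aromatise under the Lewis-acidic boron species or on work-up, and discrimination between the two vinyl arms may be incomplete. The fallback gives up catalyst control and sets out from 10. Reduction with NaBH4 (MeOH/CH2Cl2, −78 °C, basic work-up, no Lewis acid) gives 11 together with its C4' epimer F6, which are diastereomers because of the drimane unit. They are to be separated on triethylamine-deactivated silica or by preparative HPLC, and F6 is returned to 10 with MnO2. The route continues from 11.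

**Further compounds**

F1 | step 5 | tert-butyl(3-bromo-4-methoxyphenoxy)dimethylsilane | COc1ccc(O[Si](C)(C)C(C)(C)C)cc1Br
F2 | step 5 | (drim-8(12)-en-11-yl)zinc iodide | I[Zn]C[C@H]1C(=C)CC[C@H]2C(C)(C)CCC[C@]12C
F3 | step 5 | tert-butyl[3-(drim-8(12)-en-11-yl)-4-methoxyphenoxy]dimethylsilane | COc1ccc(O[Si](C)(C)C(C)(C)C)cc1C[C@H]1C(=C)CC[C@H]2C(C)(C)CCC[C@]12C
F4 | step 5 | 3-(drim-8(12)-en-11-yl)-4-methoxyphenol | COc1ccc(O)cc1C[C@H]1C(=C)CC[C@H]2C(C)(C)CCC[C@]12C
F5 | step 9 | methyl (1R,2R,6R)-6-(drim-8(12)-en-11-yl)-2-hydroxy-5,5-dimethoxy-7-oxabicyclo[4.1.0]hept-3-ene-3-carboxylate | C=C1CC[C@H]2C(C)(C)CCC[C@]2(C)[C@H]1C[C@@]12O[C@@H]1[C@H](O)C(C(=O)OC)=CC2(OC)OC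
F6 | step 7 | (1R)-5-(drim-8(12)-en-11-yl)-2-iodo-4,4-dimethoxycyclohexa-2,5-dien-1-ol (C4' epimer of 11) | O[C@H]1C(I)=CC(OC)(OC)C(C[C@H]2C(=C)CC[C@H]3C(C)(C)CCC[C@]23C)=C1
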